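**Plan**
- Retrosynthesis: after removal of four benzyl and two TIPS ethers, the flavan is cut at C4–C4a and at C3–O(gallate) in one operation while C3–C4a is re-formed. This contracts ring C to a cis-2-aryl-3-(mesyloxymethyl)-2,3-dihydrobenzofuran and releases the protected 4-O-methylgallic acid.
- Enabling feature: C4–C4a and C3–O are vicinal, and ring A carries oxygen at both positions ortho (O1, O5) and at the position para (O7) to C4a. Both bonds can therefore come from one strongly stabilised phenonium ion bridging C4 and C3.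
- The dihydrobenzofuran is cut at C2–C3 (carbenoid C–H insertion), at the aryl–CH2CO2Et bond, at the benzylic O–CH2 bond and at C–Br, back to phloroglucinol, 3,4-bis(benzyloxy)benzyl chloride and ethyl bromoacetate.
- Forward: ring A is silylated, brominated and O-benzylated with the ring B unit; the acetate arm is attached and diazotised; the five-membered oxygen ring is closed by C–H insertion. Ring C arises last by ring enlargement in the step that also joins the gallate, and two deprotections finish.
- Stereochemistry: C2 and C3 are set together, cis and enantioselectively, by the chiral dirhodium catalyst. C2 is carried through unchanged and C3 is inverted in the phenonium opening, which maps the cis dihydrobenzofuran onto the (2R,3R) 2,3-cis flavan.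

Key step: step 11

Catalyst: the enantiomer of Rh2(PTTL)4 is chosen to give the (2S,3R) cis ester in step 6.
Numbering: flavan numbering is used for the key step (C4 is the CH2OMs carbon, C4a the ring A carbon bonded to C3 in the dihydrobenzofuran).

**Step 1**
Reactants: 1 phloroglucinol
Product: 2 3,5-bis(triisopropylsilyloxy)phenol
Conditions: TIPSCl (2.0 equiv), imidazole (4 equiv), DMF, 0 °C to rt; chromatography, mono- and tris-silyl ethers resubmitted
Reagents that add atoms: triisopropylsilyl chloride, CC(C)[Si](Cl)(C(C)C)C(C)C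
Why: Silyl ether formation under statistical control on the C3-symmetric triphenol, the bulk of TIPS slowing the third silylation so that the bis-ether can be separated and the mono- and tris-ethers resubmitted.

**Step 2**
Reactants: 2 3,5-bis(triisopropylsilyloxy)phenol
Product: 3 2-bromo-3,5-bis(triisopropylsilyloxy)phenol
Conditions: NBS (1.0 equiv, slow addition), i-Pr2NH (10 mol%), CH2Cl2, −40 to 0 °C
Reagents that add atoms: N-bromosuccinimide, O=C1CCC(=O)N1Br
Why: Amine-mediated ortho-bromination of a phenol, in which the N-bromoamine is delivered next to the hydrogen-bonded OH while the para position is shielded by its two flanking TIPS ethers, should give the 2-bromo isomer.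

**Step 3**
Reactants: 3 2-bromo-3,5-bis(triisopropylsilyloxy)phenol; 4 3,4-bis(benzyloxy)benzyl chloride
Product: 5 1-{[3,4-bis(benzyloxy)phenyl]methoxy}-2-bromo-3,5-bis(triisopropylsilyloxy)benzene
Conditions: K2CO3 (2 equiv), NaI (10 mol%), acetone, 50 °C
Reagents that add atoms: none
Why: Williamson ether synthesis with an activated benzylic chloride under mild carbonate conditions that the hindered aryl TIPS ethers should tolerate, the ortho-bromophenol being acidic enough for clean O-alkylation.

**Step 4**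
Reactants: 5 aryl bromide from step 3; 6 ethyl bromoacetate
Product: 8 ethyl 2-[2-{[3,4-bis(benzyloxy)phenyl]methoxy}-4,6-bis(triisopropylsilyloxy)phenyl]acetate, via Reformatsky reagent 7 (not isolated)
Conditions: 6, Zn dust (Me3SiCl-activated), THF, 40 °C; then 5, Pd2(dba)3 (2 mol%), XPhos (8 mol%), THF, 60 °C
Reagents that add atoms: none
Why: Negishi coupling of a Reformatsky (zinc ester enolate) reagent with an aryl bromide, which with a bulky biarylphosphine on palladium accepts electron-rich di-ortho-substituted bromides and does not touch silyl or benzyl ethers.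

**Step 5**
Reactants: 8 ethyl arylacetate from step 4
Product: 9 ethyl 2-diazo-2-[2-{[3,4-bis(benzyloxy)phenyl]methoxy}-4,6-bis(triisopropylsilyloxy)phenyl]acetate
Conditions: p-ABSA (1.5 equiv), DBU (2 equiv), MeCN, 0 °C to rt
Reagents that add atoms: 4-acetamidobenzenesulfonyl azide, CC(=O)Nc1ccc(cc1)S(=O)(=O)N=[N+]=[N-]
Why: Regitz diazo transfer to the benzylic position of an arylacetate, the standard entry to aryldiazoacetates that carry an ortho benzyloxy group.

**Step 6**
Reactants: 9 aryl diazoacetate from step 5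
Product: 10 ethyl (2S,3R)-2-[3,4-bis(benzyloxy)phenyl]-4,6-bis(triisopropylsilyloxy)-2,3-dihydro-1-benzofuran-3-carboxylate (2-aryl and 3-ester groups cis)
Conditions: Rh2(PTTL)4 (dirhodium tetrakis[N-phthaloyl-tert-leucinate], 1 mol%, the enantiomer that gives 10), toluene, −60 °C
Reagents that add atoms: none
Why: Intramolecular rhodium-carbenoid 1,5 C–H insertion into the ring B benzylic ether C–H, for which Rh2(PTTL)4 is known to give cis-2-aryl-2,3-dihydrobenzofuran-3-carboxylates enantioselectively, so that C2 and C3 are set together under catalyst control while the silyl ethers on ring A offer no competing activated C–H bond.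

**Step 7**
Reactants: 10 cis ester from step 6
Product: 11 [(2S,3S)-2-[3,4-bis(benzyloxy)phenyl]-4,6-bis(triisopropylsilyloxy)-2,3-dihydro-1-benzofuran-3-yl]methanol (cis)
Conditions: i-Bu2AlH (3 equiv), CH2Cl2, −78 to −40 °C; aq. potassium sodium tartrate
Reagents that add atoms: none
Why: Ester reduction with a Lewis acidic, non-basic aluminium hydride at low temperature, so that the epimerisable cis C3 centre is not enolised and both stereocentres are kept.

**Step 8**
Reactants: 11 cis alcohol from step 7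
Product: 12 [(2S,3S)-2-[3,4-bis(benzyloxy)phenyl]-4,6-bis(triisopropylsilyloxy)-2,3-dihydro-1-benzofuran-3-yl]methyl methanesulfonate (cis)
Conditions: Ms2O (1.3 equiv), i-Pr2NEt (2 equiv), CH2Cl2, −30 °C; cold aqueous work-up, used at once
Reagents that add atoms: methanesulfonic anhydride, CS(=O)(=O)OS(C)(=O)=O
Why: O-sulfonylation of the primary alcohol, done with the anhydride and a hindered amine so that no chloride is present to open the ionisation-prone product, which is therefore used directly.

**Step 9**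
Reactants: 13 3,5-dihydroxy-4-methoxybenzoic acid
Product: 14 benzyl 3,5-bis(benzyloxy)-4-methoxybenzoate
Conditions: BnBr (3.5 equiv), K2CO3 (4 equiv), DMF, 60 °C
Reagents that add atoms: benzyl bromide, BrCc1ccccc1
Why: Williamson O-benzylation of both phenols with concurrent alkylation of the carboxylate, giving one fully benzylated product.

**Step 10**
Reactants: 14 benzyl 3,5-bis(benzyloxy)-4-methoxybenzoate
Product: 15 3,5-bis(benzyloxy)-4-methoxybenzoic acid
Conditions: NaOH (3 equiv), THF/MeOH/H2O, 60 °C; then 1 M HCl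
Reagents that add atoms: sodium hydroxide, [Na+].[OH-]
Why: Saponification of the benzyl ester, to which the benzyl and methyl aryl ethers are inert.

**Step 11**
Reactants: 12 cis mesylate from step 8; 15 3,5-bis(benzyloxy)-4-methoxybenzoic acid
Product: 17 (2R,3R)-2-[3,4-bis(benzyloxy)phenyl]-5,7-bis(triisopropylsilyloxy)-3,4-dihydro-2H-chromen-3-yl 3,5-bis(benzyloxy)-4-methoxybenzoate, via phenonium ion 16 (not isolated)
Conditions: 15 (3 equiv), i-Pr2NEt (2 equiv, less than the acid so that no fluoroalkoxide forms), (CF3)2CHOH/CH2Cl2 (1:1), 0 to 25 °C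
Reagents that add atoms: none
Why: Proposed new method: in the ionising, weakly nucleophilic fluoroalcohol the C3–C4a bond of 12 can lie anti to the C4–OMs bond, so the ring A ipso carbon C4a, with oxygen at both ortho positions and at the para position, displaces mesylate to give the cyclopropane-bridged cyclohexadienyl cation 16, which the carboxylate of 15 opens at secondary C3 anti to the departing C4a, making C4–C4a and C3–O and breaking C3–C4a. The closest known reactions are solvolytic 1,2-aryl shifts of 2-arylpropyl sulfonates through phenonium ions, which give the rearranged secondary esters, and the radical neophyl enlargement of dihydrobenzofuran-3-ylmethyl to chroman-3-yl; a cationic enlargement of a dihydrobenzofuran to a flavan with capture by an external carboxylate has not been shown. Ring C is closed by ring enlargement and not by cyclisation: 3-exo-tet participation of the aryl carbon followed by cleavage of the ring-fusion bond moves C4a from C3 to C4 and turns the five-membered oxygen ring into the six-membered one. C3 is the only centre formed and is under substrate control, the SN2-like opening inverting the configuration installed in step 6, while C2 is not touched, so the cis dihydrobenzofuran maps onto the 2,3-cis (2R,3R) flavan. The step needs opening at the secondary instead of the primary carbon and must outrun direct displacement of mesylate, capture by solvent and a hydride or ring B shift from C2: the fluoroalcohol should make the opening carbocation-like so that the more substituted carbon is attacked with release of the bicyclo[3.1.0] strain, its hydrogen bonding damps direct SN2 attack of the carboxylate at the β-branched primary carbon, the three oxygen donors make aryl participation fast, and neither the C2–H nor the C2–aryl bond of the five-membered ring can align anti to the breaking bond.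

**Step 12**
Reactants: 17 bis-TIPS tetra-O-benzyl ester from step 11
Product: 18 (2R,3R)-2-[3,4-bis(benzyloxy)phenyl]-5,7-dihydroxy-3,4-dihydro-2H-chromen-3-yl 3,5-bis(benzyloxy)-4-methoxybenzoate
Conditions: Bu4NF (2.5 equiv), AcOH (3 equiv), THF, 0 °C
Reagents that add atoms: none
Why: Fluoride-mediated cleavage of the two aryl silyl ethers, buffered with acetic acid so that the liberated phenoxides neither hydrolyse nor transfer the C3 ester and C2 is not epimerised.

**Step 13**
Reactants: 18 tetra-O-benzyl diphenol from step 12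
Product: 19 epicatechin 3-O-(4-O-methylgallate), (2R,3R)-2-(3,4-dihydroxyphenyl)-5,7-dihydroxy-3,4-dihydro-2H-chromen-3-yl 3,5-dihydroxy-4-methoxybenzoate
Conditions: H2 (1 atm), Pd(OH)2/C, THF/MeOH (1:1), rt
Reagents that add atoms: none
Why: Catalytic hydrogenolysis of the four benzyl ethers over Pd(OH)2/C under neutral conditions, which should leave the aryl ester, the methyl ether and the flavan C2–O bond intact and makes no change at C2 or C3.

**Compound list**
1 | phloroglucinol | Oc1cc(O)cc(O)c1 | starting material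
2 | 3,5-bis(triisopropylsilyloxy)phenol | Oc1cc(O[Si](C(C)C)(C(C)C)C(C)C)cc(O[Si](C(C)C)(C(C)C)C(C)C)c1 | intermediate
3 | 2-bromo-3,5-bis(triisopropylsilyloxy)phenol | Oc1cc(O[Si](C(C)C)(C(C)C)C(C)C)cc(O[Si](C(C)C)(C(C)C)C(C)C)c1Br | intermediate
4 | 3,4-bis(benzyloxy)benzyl chloride | ClCc1ccc(OCc2ccccc2)c(OCc2ccccc2)c1 | starting material
5 | 1-{[3,4-bis(benzyloxy)phenyl]methoxy}-2-bromo-3,5-bis(triisopropylsilyloxy)benzene | Brc1c(OCc2ccc(OCc3ccccc3)c(OCc3ccccc3)c2)cc(O[Si](C(C)C)(C(C)C)C(C)C)cc1O[Si](C(C)C)(C(C)C)C(C)C | intermediate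
6 | ethyl bromoacetate | CCOC(=O)CBr | starting material
7 | (2-ethoxy-2-oxoethyl)zinc bromide (Reformatsky reagent, not isolated) | CCOC(=O)C[Zn]Br | intermediate
8 | ethyl 2-[2-{[3,4-bis(benzyloxy)phenyl]methoxy}-4,6-bis(triisopropylsilyloxy)phenyl]acetate | CCOC(=O)Cc1c(OCc2ccc(OCc3ccccc3)c(OCc3ccccc3)c2)cc(O[Si](C(C)C)(C(C)C)C(C)C)cc1O[Si](C(C)C)(C(C)C)C(C)C | intermediate
9 | ethyl 2-diazo-2-[2-{[3,4-bis(benzyloxy)phenyl]methoxy}-4,6-bis(triisopropylsilyloxy)phenyl]acetate | CCOC(=O)C(=[N+]=[N-])c1c(OCc2ccc(OCc3ccccc3)c(OCc3ccccc3)c2)cc(O[Si](C(C)C)(C(C)C)C(C)C)cc1O[Si](C(C)C)(C(C)C)C(C)C | intermediate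
10 | ethyl (2S,3R)-2-[3,4-bis(benzyloxy)phenyl]-4,6-bis(triisopropylsilyloxy)-2,3-dihydro-1-benzofuran-3-carboxylate (cis) | CCOC(=O)[C@@H]1c2c(O[Si](C(C)C)(C(C)C)C(C)C)cc(O[Si](C(C)C)(C(C)C)C(C)C)cc2O[C@@H]1c1ccc(OCc2ccccc2)c(OCc2ccccc2)c1 | intermediate
11 | [(2S,3S)-2-[3,4-bis(benzyloxy)phenyl]-4,6-bis(triisopropylsilyloxy)-2,3-dihydro-1-benzofuran-3-yl]methanol (cis) | OC[C@@H]1c2c(O[Si](C(C)C)(C(C)C)C(C)C)cc(O[Si](C(C)C)(C(C)C)C(C)C)cc2O[C@@H]1c1ccc(OCc2ccccc2)c(OCc2ccccc2)c1 | intermediate
12 | [(2S,3S)-2-[3,4-bis(benzyloxy)phenyl]-4,6-bis(triisopropylsilyloxy)-2,3-dihydro-1-benzofuran-3-yl]methyl methanesulfonate (cis) | CS(=O)(=O)OC[C@@H]1c2c(O[Si](C(C)C)(C(C)C)C(C)C)cc(O[Si](C(C)C)(C(C)C)C(C)C)cc2O[C@@H]1c1ccc(OCc2ccccc2)c(OCc2ccccc2)c1 | intermediate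
13 | 3,5-dihydroxy-4-methoxybenzoic acid | COc1c(O)cc(C(=O)O)cc1O | starting material
14 | benzyl 3,5-bis(benzyloxy)-4-methoxybenzoate | COc1c(OCc2ccccc2)cc(C(=O)OCc2ccccc2)cc1OCc1ccccc1 | intermediate
15 | 3,5-bis(benzyloxy)-4-methoxybenzoic acid | COc1c(OCc2ccccc2)cc(C(=O)O)cc1OCc1ccccc1 | intermediate
16 | spiro phenonium ion, methanesulfonate ion pair (C4a bridges C3 and C4; cyclopropane cis-fused to the five-membered ring on the face of the C2 aryl group; not isolated) | C1[C@H]2[C@@H](c4ccc(OCc5ccccc5)c(OCc5ccccc5)c4)[O+]=C3C=C(O[Si](C(C)C)(C(C)C)C(C)C)C=C(O[Si](C(C)C)(C(C)C)C(C)C)[C@]123.CS(=O)(=O)[O-] | intermediate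
17 | (2R,3R)-2-[3,4-bis(benzyloxy)phenyl]-5,7-bis(triisopropylsilyloxy)-3,4-dihydro-2H-chromen-3-yl 3,5-bis(benzyloxy)-4-methoxybenzoate | COc1c(OCc2ccccc2)cc(C(=O)O[C@@H]2Cc3c(O[Si](C(C)C)(C(C)C)C(C)C)cc(O[Si](C(C)C)(C(C)C)C(C)C)cc3O[C@@H]2c2ccc(OCc3ccccc3)c(OCc3ccccc3)c2)cc1OCc1ccccc1 | intermediate
18 | (2R,3R)-2-[3,4-bis(benzyloxy)phenyl]-5,7-dihydroxy-3,4-dihydro-2H-chromen-3-yl 3,5-bis(benzyloxy)-4-methoxybenzoate | COc1c(OCc2ccccc2)cc(C(=O)O[C@@H]2Cc3c(O)cc(O)cc3O[C@@H]2c2ccc(OCc3ccccc3)c(OCc3ccccc3)c2)cc1OCc1ccccc1 | intermediate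
19 | epicatechin 3-O-(4-O-methylgallate) | COc1c(O)cc(C(=O)O[C@@H]2Cc3c(O)cc(O)cc3O[C@@H]2c2ccc(O)c(O)c2)cc1O | target

**Count**
Total steps: 13. Longest linear sequence: 11 steps (steps 1–8, 11, 12, 13, from phloroglucinol); the acid branch (steps 9–10) joins at step 11.

**Steps most likely to fail**

1. Step 11 (ring enlargement).
What may go wrong: the bridged cation may be opened at the primary carbon, which returns the five-membered ring as its primary ester. It may also be captured by the fluoroalcohol, or ionise at C2–O1 with loss of the C2 configuration.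
Fallback, known reaction types only, from ester 10 to 17: the aryl shift is moved to the ketone oxidation level. The potassium enolate of 10 (KN(SiMe3)2, THF, −78 °C) is hydroxylated with 2-(phenylsulfonyl)-3-phenyloxaziridine to the tertiary α-hydroxy ester F1. LiBH4 reduction gives the diol F2, and TsCl in pyridine gives the primary monotosylate F3. Forming the magnesium alkoxide (i-PrMgCl, 1 equiv, toluene, 0 to 60 °C) triggers a semipinacol ring enlargement in which ring A migrates from C3 to the CH2 carbon, giving the flavan-3-one F4. LiBH(s-Bu)3 at −78 °C, the reduction known to give 2,3-cis flavan-3-ols from such ketones, gives the flavan-3-ol F5. Steglich esterification (DCC, DMAP, CH2Cl2) with acid 15 then returns to the route at 17.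

2. Step 6 (C–H insertion).
What may go wrong: the carbenoid carbon sits between two ortho substituents, so the aryl ring is twisted out of conjugation. The cis/trans ratio and the enantioselectivity may then fall below those of mono-ortho-substituted aryldiazoacetates.
Fallback from bromide 5 to alcohol 11: auxiliary control with separation of diastereomers. Negishi coupling of 5 with the zinc reagent made from (−)-menthyl bromoacetate gives the menthyl arylacetate F6, and diazo transfer as in step 5 gives the menthyl diazo ester F7. Insertion with whichever enantiomer of Rh2(PTTL)4 forms the matched pair gives the cis menthyl ester F8, freed from minor diastereomers by chromatography or crystallisation. Reduction with i-Bu2AlH releases menthol and gives 11.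

3. Step 5 (diazo transfer).
What may go wrong: deprotonation of the hindered, electron-rich arylacetate by DBU may be too slow, so that the sulfonyl azide is consumed unproductively.
Fallback from bromide 5 to diazo ester 9 (Bamford–Stevens route): bromine–lithium exchange (n-BuLi, THF, −78 °C) and acylation with diethyl oxalate give the arylglyoxylate F9. Condensation with TsNHNH2 gives the tosylhydrazone F10. Et3N or DBU in CH2Cl2 then eliminates sulfinate to give 9.

**Further compounds**
F1 | step 11 | ethyl 2-[3,4-bis(benzyloxy)phenyl]-3-hydroxy-4,6-bis(triisopropylsilyloxy)-2,3-dihydro-1-benzofuran-3-carboxylate (OH trans to the 2-aryl group) | CCOC(=O)[C@]1(O)c2c(O[Si](C(C)C)(C(C)C)C(C)C)cc(O[Si](C(C)C)(C(C)C)C(C)C)cc2O[C@@H]1c1ccc(OCc2ccccc2)c(OCc2ccccc2)c1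
F2 | step 11 | 2-[3,4-bis(benzyloxy)phenyl]-3-(hydroxymethyl)-4,6-bis(triisopropylsilyloxy)-2,3-dihydro-1-benzofuran-3-ol (OH trans to the 2-aryl group) | OC[C@]1(O)c2c(O[Si](C(C)C)(C(C)C)C(C)C)cc(O[Si](C(C)C)(C(C)C)C(C)C)cc2O[C@@H]1c1ccc(OCc2ccccc2)c(OCc2ccccc2)c1
F3 | step 11 | {2-[3,4-bis(benzyloxy)phenyl]-3-hydroxy-4,6-bis(triisopropylsilyloxy)-2,3-dihydro-1-benzofuran-3-yl}methyl 4-methylbenzenesulfonate | Cc1ccc(cc1)S(=O)(=O)OC[C@]1(O)c2c(O[Si](C(C)C)(C(C)C)C(C)C)cc(O[Si](C(C)C)(C(C)C)C(C)C)cc2O[C@@H]1c1ccc(OCc2ccccc2)c(OCc2ccccc2)c1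
F4 | step 11 | (2R)-2-[3,4-bis(benzyloxy)phenyl]-5,7-bis(triisopropylsilyloxy)chroman-3-one | O=C1Cc2c(O[Si](C(C)C)(C(C)C)C(C)C)cc(O[Si](C(C)C)(C(C)C)C(C)C)cc2O[C@@H]1c1ccc(OCc2ccccc2)c(OCc2ccccc2)c1
F5 | step 11 | (2R,3R)-2-[3,4-bis(benzyloxy)phenyl]-5,7-bis(triisopropylsilyloxy)chroman-3-ol | O[C@@H]1Cc2c(O[Si](C(C)C)(C(C)C)C(C)C)cc(O[Si](C(C)C)(C(C)C)C(C)C)cc2O[C@@H]1c1ccc(OCc2ccccc2)c(OCc2ccccc2)c1
F6 | step 6 | (1R,2S,5R)-menthyl 2-[2-{[3,4-bis(benzyloxy)phenyl]methoxy}-4,6-bis(triisopropylsilyloxy)phenyl]acetate | CC(C)[C@@H]1CC[C@@H](C)C[C@H]1OC(=O)Cc4c(OCc2ccc(OCc3ccccc3)c(OCc3ccccc3)c2)cc(O[Si](C(C)C)(C(C)C)C(C)C)cc4O[Si](C(C)C)(C(C)C)C(C)C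
F7 | step 6 | (1R,2S,5R)-menthyl 2-diazo-2-[2-{[3,4-bis(benzyloxy)phenyl]methoxy}-4,6-bis(triisopropylsilyloxy)phenyl]acetate | CC(C)[C@@H]1CC[C@@H](C)C[C@H]1OC(=O)C(=[N+]=[N-])c4c(OCc2ccc(OCc3ccccc3)c(OCc3ccccc3)c2)cc(O[Si](C(C)C)(C(C)C)C(C)C)cc4O[Si](C(C)C)(C(C)C)C(C)C
F8 | step 6 | (1R,2S,5R)-menthyl (2S,3R)-2-[3,4-bis(benzyloxy)phenyl]-4,6-bis(triisopropylsilyloxy)-2,3-dihydro-1-benzofuran-3-carboxylate (cis) | CC(C)[C@@H]1CC[C@@H](C)C[C@H]1OC(=O)[C@@H]4c5c(O[Si](C(C)C)(C(C)C)C(C)C)cc(O[Si](C(C)C)(C(C)C)C(C)C)cc5O[C@@H]4c2ccc(OCc3ccccc3)c(OCc3ccccc3)c2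
F9 | step 5 | ethyl 2-oxo-2-[2-{[3,4-bis(benzyloxy)phenyl]methoxy}-4,6-bis(triisopropylsilyloxy)phenyl]acetate | CCOC(=O)C(=O)c1c(OCc2ccc(OCc3ccccc3)c(OCc3ccccc3)c2)cc(O[Si](C(C)C)(C(C)C)C(C)C)cc1O[Si](C(C)C)(C(C)C)C(C)C
F10 | step 5 | ethyl 2-[2-{[3,4-bis(benzyloxy)phenyl]methoxy}-4,6-bis(triisopropylsilyloxy)phenyl]-2-(tosylhydrazono)acetate | CCOC(=O)C(=NNS(=O)(=O)c1ccc(C)cc1)c1c(OCc2ccc(OCc3ccccc3)c(OCc3ccccc3)c2)cc(O[Si](C(C)C)(C(C)C)C(C)C)cc1O[Si](C(C)C)(C(C)C)C(C)C
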